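At the reading of 10.0 h, red, charged with 0.75 mol% of the catalyst G, stood at 10% of the product J, and amber, with 0.34 mol%, at 5%.

| setting | amber | red | green | flask |
|---|---|---|---|---|
| X | 0.30 M | 0.30 M | 0.45 M | 0.30 M |
| D | 5 equiv | 5 equiv | 5 equiv | 5.00 equiv |
| G | 0.34 mol% | 0.75 mol% | 0.5 mol% | 0.5 mol% |
| remark | run made earlier | run made earlier | run made earlier |  |

| amber: time / h | amber: J / % | red: time / h | red: J / % | green: time / h | green: J / % |
|---|---|---|---|---|---|
| 0.833 | 0 | 2.00 | 1 | 0.833 | 0 |
| 2.50 | 0 | 4.00 | 1 | 2.50 | 2 |
| 4.00 | 0 | 6.00 | 3 | 4.00 | 5 |
| 6.00 | 0 | 8.00 | 8 | 6.00 | 10 |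
| 10.0 | 5 | 10.0 | 10 | 10.0 | 21 |

(standard deviation of a reading: 1.5 percentage points)

1. factor on the rate of making J when 50% of the X are converted if G is charged twice over
2. factor on the rate when 50% of the X are converted if G is charged at 0.1 mol% instead



Did J follow G at a set time? From amber to red, J differed by a factor of 2.00 for a factor of 2.21 in G, so within a scatter of 1.5 percentage points it did.

How did J grow with time? In green it rose by a factor of 4.20 from 4.00 h to 10.0 h, while time grew by a factor of 2.50. The rate in green was therefore climbing, as in an induction period, and I took J as proportional to G times time squared.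

Did the climb last until 50% conversion? Taking the substrate X as first order, I carried red's reading over to the flask's G, which put that conversion at about 31.4 h, later than the last reading, so the readings left this open. If the climb lasted, the rate there, G times time, went with the square root of the ratio of charges, which I call the root factor 1.41 for a doubled charge and 0.447 for 0.1 mol%. If it had ended, the rate went with G itself. So I committed to between 1.41 and 2 for the doubled charge, and between 0.200 and 0.447 for the small one.

The forecast took “roughly first order in G” and gave 1.9 and 0.21.

The flask gave 1.56 for the doubled charge, above the root factor and below 2, and 0.289 for 0.1 mol%.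

D + G → Q + E (k = 0.0217 M⁻¹ h⁻¹); X + D + Q → Q + J (k = 24.0 M⁻² h⁻¹) In this flask G turned into Q, the working form, with a time of 30.7 h at the reagent D as charged, against 34.6 h to reach 50% conversion. At that conversion Q was 65.9% of the catalyst.

The readings stem from a simulated flask for substances that don't exist; noise was put on by code.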